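Reading a flat curve as a finished reaction is the pitfall: in birch the complex with two exchanged stops climbing while starting complex is still present.

the same everywhere: incoming ligand 0.263 M

|  | starting complex | temperature | remark | time |
|---|---|---|---|---|
| birch | 0.25 M | −20 °C | the very flask that is asked about, followed so far |  |
| alder | 0.38 M | −14 °C | run made earlier |  |
| flask | 0.25 M | −20 °C |  | 2.0 d |

| run | time / h | complex with two exchanged / % | starting complex / % |
|---|---|---|---|
| birch | 5.00 | 34.6 | 44.1 |
| birch | 10.0 | 39.0 | 37.4 |
| birch | 15.0 | 40.0 | 35.0 |
| birch | 20.0 | 40.4 | 33.5 |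
| birch | 25.0 | 39.9 | 31.6 |
| birch | 30.0 | 39.7 | 30.6 |
| alder | 6.00 | 25.4 | 46.7 |
| alder | 12.0 | 24.7 | 40.1 |
| alder | 20.0 | 24.8 | 34.2 |
| alder | 25.0 | 25.4 | 30.8 |
| alder | 30.0 | 26.6 | 29.0 |
| alder | 40.0 | 26.2 | 25.0 |

(each reading ± 0.5 percentage points)

- additions bring no volume worth counting
- the numbers in the tables scatter with a standard deviation of 0.5 percentage points

- noon: at 2.0 d raise the temperature by 20 K, then wait 50 h
- dawn: at 2.0 d take out 90 % of the leaving ligand then present, then wait 50 h
- dusk: at 2.0 d add incoming ligand, 100 % of the amount charged, then wait 50 h
- winter: change nothing and wait 50 h more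

* complex with two exchanged, in percent of the starting complex first charged, at 2.0 d
* the remedy with the largest gain of complex with two exchanged, or "none" below 2 percentage points (noon / dawn / dusk / winter / none)
* complex with two exchanged present, in percent of the starting complex first charged, after noon
* complex with two exchanged present, in percent of the starting complex first charged, after winter

1. Each exchange uses one incoming ligand and is taken as proportional to its concentration, so that concentration sets the clock of the flask.

2. First extreme: incoming ligand held at its charge. This is pseudo-first-order, with one time constant. The first birch reading gives 6.11 h, and that leaves 0.737 % of the starting complex at 30.0 h. Birch reads 30.6 %, far above it, so the ligand is not held.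

3. Second extreme: the second exchange is instant and incoming ligand goes strictly in pairs. The product then reaches the ligand ceiling, the charged incoming ligand over twice the charged starting complex: 52.6 % for birch. Incoming ligand is the limiting reagent here, with 0.263 M less than twice 0.25 M.

4. The real flask lies under that ceiling. Birch's last reading, 39.7 %, is 0.755 of it. Alder has a ceiling of 34.6 %, and its last reading, 26.2 %, is 0.757 of that.

5. My reckoning: alder's share of birch's ceiling gives 39.8 % at 2.0 d. Dusk brings the incoming ligand to 0.526 M in all, more than the 0.500 M that pairs need, so starting complex becomes the limiting reagent and the ceiling rises to 100 %, while noon, dawn and winter add no incoming ligand and leave it at 52.6 %, so dusk is my choice.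

The forecast says 40 % now, dusk as the remedy, 40.5 % after noon and 40 % after winter, on the ground that “Fresh ligand converts the intermediate and the remaining starting complex”.

The flask gives 40.3 % now and dusk as the remedy, with a gain of 30 points. Winter gives 40.6 %. Noon gives 31.7 %, less than the forecast's 40.5 %.

    starting complex + incoming ligand ⇌ leaving ligand + complex with one exchanged (K = 3.50, k = 1.60 L mol⁻¹ h⁻¹, Ea = 45.0 kJ mol⁻¹, ΔH = −46.0 kJ mol⁻¹)
    complex with one exchanged + incoming ligand ⇌ leaving ligand + complex with two exchanged (K = 15.0, k = 6.20 L mol⁻¹ h⁻¹, Ea = 44.0 kJ mol⁻¹, ΔH = −33.0 kJ mol⁻¹)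
    complex with two exchanged + incoming ligand ⇌ leaving ligand + complex with three exchanged (K = 0.120, k = 0.270 L mol⁻¹ h⁻¹, Ea = 53.0 kJ mol⁻¹, ΔH = −30.0 kJ mol⁻¹)
    2 starting complex → homo dimer (k = 0.0450 L mol⁻¹ h⁻¹, Ea = 57.0 kJ mol⁻¹)
    crystals ⇌ leaving ligand, rate k5*(cs5 - [leaving ligand]) while solid is left; crystals form when [leaving ligand] > cs5 (solubility = 0.0880 M, k = 1.70 h⁻¹)
    (constants at −20 °C)

Birch at 2.0 d stands at 0.766 of its ligand ceiling, with 5.5 % of its incoming ligand left. The neighbouring flask is the same flask charged with 0.45 M of incoming ligand. Its ceiling is 90.0 %, and alder's share of that gives 68.1 %. At 2.0 d, the neighbouring flask has 7.68 % of its incoming ligand left and holds 71.9 % of complex with two exchanged.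

Readings and results are simulated with constants of no real substance; scatter was added.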